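The route rests on disconnecting the benzofuran-3-one ring between its ring oxygen O1 and aryl carbon C7a. The key step exploits that O1 sits on spiro carbon C2, alpha to the C3 ketone, while C7a is ortho to that ketone and meta to the oxygens at C4 and C6: a tertiary alkoxide displaces an ortho fluoride by intramolecular SNAr, closing the ring and creating the spiro junction in one operation. The precursor is a 9-aroyl-9-hydroxy-8,9-dihydrofuro[2,3-h]chromenone with its hemiketal oxygen capped as benzyl ketal, made by enantioselective ortho-Friedel–Crafts addition of a 7-hydroxyflavonol to a diaryl vicinal triketone. Hydrogenolysis of seven benzyl groups finishes.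

Key step: step 9

Assumption: the hemiketal carbon of the target epimerises by ring–chain tautomerism and the drawn configuration (hydroxyl cis to the benzofuranone carbonyl) is taken as the thermodynamic one, so only the spiro carbon must be set; the sense of induction in step 8 is assumed as written, the quinidine-derived pseudoenantiomer of the catalyst being used otherwise.

Step 1
Reactants: 1 kaempferol
Product: 2 7-O-(methoxymethyl)kaempferol
Conditions: MOMCl (1.05 equiv), K2CO3 (1.1 equiv), acetone, 0 °C to rt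
Reagents that add atoms: chloromethyl methyl ether, COCCl
Why: Williamson-type O-alkylation in which one equivalent of weak base ionises only the 7-OH, the most acidic hydroxyl (para to the pyranone carbonyl), while the 5-OH is chelated and the 3- and 4'-OH are less acidic.

Step 2
Reactants: 2 7-O-(methoxymethyl)kaempferol
Product: 3 3,5-bis(benzyloxy)-2-[4-(benzyloxy)phenyl]-7-(methoxymethoxy)-4H-chromen-4-one
Conditions: BnBr (4 equiv), K2CO3 (5 equiv), DMF, 70 °C, N2
Reagents that add atoms: benzyl bromide, BrCc1ccccc1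
Why: Williamson etherification of the three remaining hydroxyls, excess reagent and heat being needed for the hydrogen-bonded 5-OH; the MOM acetal is stable to base.

Step 3
Reactants: 3 3,5-bis(benzyloxy)-2-[4-(benzyloxy)phenyl]-7-(methoxymethoxy)-4H-chromen-4-one
Product: 4 3,5-bis(benzyloxy)-2-[4-(benzyloxy)phenyl]-7-hydroxy-4H-chromen-4-one
Conditions: HCl (0.5 M), MeOH–THF, 50 °C
Reagents that add atoms: none
Why: Acid-catalysed acetal exchange with methanol cleaves the MOM ether alone, because aryl benzyl ethers do not ionise under these conditions.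

Step 4
Reactants: 5 5-fluorobenzene-1,3-diol
Product: 6 1,3-bis(benzyloxy)-5-fluorobenzene
Conditions: BnBr (2.2 equiv), K2CO3 (3 equiv), DMF, 50 °C
Reagents that add atoms: benzyl bromide, BrCc1ccccc1
Why: Williamson etherification of both phenols; the unactivated aryl fluoride is inert.

Step 5
Reactants: 6 1,3-bis(benzyloxy)-5-fluorobenzene
Product: 8 2,4-bis(benzyloxy)-6-fluorobenzaldehyde, via iminium salt 7 (not isolated)
Conditions: POCl3 (1.5 equiv), DMF, 0 to 70 °C; then ice–water, rt
Reagents that add atoms: N,N-dimethylformamide, CN(C)C=O (formyl carbon); water, O (carbonyl oxygen)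
Why: Vilsmeier–Haack formylation, in which the chloroiminium ion attacks C2 (ortho to one benzyloxy group, para to the other, next to the small fluorine) rather than the more hindered C4 between the two benzyloxy groups, and the iminium salt is hydrolysed on work-up.

Step 6
Reactants: 8 2,4-bis(benzyloxy)-6-fluorobenzaldehyde, 9 1-[4-(benzyloxy)phenyl]ethanone
Product: 11 racemic 3-[2,4-bis(benzyloxy)-6-fluorophenyl]-1-[4-(benzyloxy)phenyl]-3-hydroxypropan-1-one, via lithium enolate 10 (not isolated)
Conditions: 9, LDA (1.05 equiv), THF, −78 °C; then 8, −78 °C; AcOH quench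
Reagents that add atoms: none
Why: Directed aldol addition of the preformed lithium enolate to a non-enolisable aldehyde at low temperature, which avoids self-condensation and attack on the aryl fluoride; the carbinol centre is formed racemic and is oxidised away in step 7.

Step 7
Reactants: 11 racemic 3-[2,4-bis(benzyloxy)-6-fluorophenyl]-1-[4-(benzyloxy)phenyl]-3-hydroxypropan-1-one
Product: 13 1-[2,4-bis(benzyloxy)-6-fluorophenyl]-3-[4-(benzyloxy)phenyl]propane-1,2,3-trione, via 1,3-diketone 12 (not isolated)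
Conditions: Dess–Martin periodinane (3.5 equiv), pyridine (5 equiv), CH2Cl2, rt; then aq. NaHCO3; azeotropic drying with toluene
Reagents that add atoms: Dess–Martin periodinane, CC(=O)OI1(OC(C)=O)(OC(C)=O)OC(=O)c2ccccc12 (oxygen of the central carbonyl)
Why: Tandem Dess–Martin oxidation known for β-hydroxy ketones: the carbinol is oxidised to the 1,3-diketone, whose enol is then oxidised at the central carbon by further periodinane to the vicinal triketone, leaving benzyl ethers and the aryl fluoride untouched.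

Step 8
Reactants: 4 3,5-bis(benzyloxy)-2-[4-(benzyloxy)phenyl]-7-hydroxy-4H-chromen-4-one, 13 1-[2,4-bis(benzyloxy)-6-fluorophenyl]-3-[4-(benzyloxy)phenyl]propane-1,2,3-trione
Product: 16 (8R,9S)-3,5,8-tris(benzyloxy)-9-[2,4-bis(benzyloxy)-6-fluorobenzoyl]-2,8-bis[4-(benzyloxy)phenyl]-9-hydroxy-8,9-dihydro-4H-furo[2,3-h]chromen-4-one, via open-chain carbinol 14 (not isolated), via hemiketal 15 (not isolated)
Conditions: quinine-derived bifunctional squaramide (9-amino-9-deoxy-epi-quinine N-[3,5-bis(trifluoromethyl)phenyl]squaramide, 10 mol %), 4 Å molecular sieves, CH2Cl2, −20 °C to rt; then BnOH (10 equiv), camphorsulfonic acid (30 mol %), rt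
Reagents that add atoms: benzyl alcohol, OCc1ccccc1
Why: Proposed new method: the quinuclidine of the catalyst ionises the acidic 7-OH of 4 while the squaramide N–H pair binds the central, most electrophilic carbonyl of 13 together with the coplanar 4-benzyloxybenzoyl carbonyl, so that C8 (ortho to the phenoxide, C6 being shielded by the 5-benzyloxy group) should add to one face with the twisted 2,6-disubstituted aroyl group turned away, which sets the carbinol centre (R in 14, S in 15 and 16 through a change of CIP priorities only); the phenol then closes 5-exo-trig onto the unhindered 4-benzyloxybenzoyl ketone, and acid-catalysed exchange with benzyl alcohol through the 4-alkoxyphenyl-stabilised oxocarbenium ion caps the hemiketal under thermodynamic control (aryl trans to aroyl; this centre is re-equilibrated in step 10 in any case); the closest known reactions are the cinchona-squaramide-catalysed enantioselective ortho Friedel–Crafts hydroxyalkylation of naphthols and electron-rich phenols with isatins and trifluoropyruvates, and the uncatalysed addition of phenols to ninhydrin and diaryl triketones, which gives the same 2,3-dihydroxy-2,3-dihydrobenzofuran motif.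

Step 9
Reactants: 16 (8R,9S)-3,5,8-tris(benzyloxy)-9-[2,4-bis(benzyloxy)-6-fluorobenzoyl]-2,8-bis[4-(benzyloxy)phenyl]-9-hydroxy-8,9-dihydro-4H-furo[2,3-h]chromen-4-one
Product: 17 (2S,8'R)-3',4,5',6,8'-pentakis(benzyloxy)-2',8'-bis[4-(benzyloxy)phenyl]-8'H-spiro[1-benzofuran-2,9'-furo[2,3-h]chromene]-3,4'-dione
Conditions: Cs2CO3 (2 equiv), DMSO, 70 °C
Reagents that add atoms: none
Why: Cs2CO3 deprotonates the tertiary α-ketol O–H at C9 and the alkoxide adds to the fluorine-bearing aryl carbon ortho to the ketone, giving an anionic σ-adduct whose charge is delocalised into the carbonyl, from which fluoride leaves to restore the arene (intramolecular SNAr, addition–elimination). The closest known reaction is the base-mediated cyclisation of 2-fluorophenyl α-hydroxy ketones to benzofuran-3(2H)-ones. The only ring closed is the five-membered benzofuranone, formed by attack of oxygen on trigonal C7a (5-exo-trig with respect to the C7a=C7 bond of the arene). No new stereocentre is formed: the spiro carbon keeps the S configuration of C9 because none of its bonds is broken, and the ketal carbon is untouched. Chemoselectivity rests on the benzyl ketal, which removes the hemiketal oxygen as a competing nucleophile (it would give a six-membered chromanone ketal) and prevents ring opening to a base-labile 2-hydroxy-1,3-diketone or retro-addition, so the C9 alkoxide is the only nucleophile. Site selectivity rests on fluoride being the only leaving group ortho to the carbonyl, with both benzyloxy groups meta to it and therefore not deactivating.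

Step 10
Reactants: 17 (2S,8'R)-3',4,5',6,8'-pentakis(benzyloxy)-2',8'-bis[4-(benzyloxy)phenyl]-8'H-spiro[1-benzofuran-2,9'-furo[2,3-h]chromene]-3,4'-dione
Product: 18 (2S,8'R)-3',4,5',6,8'-pentahydroxy-2',8'-bis(4-hydroxyphenyl)-8'H-spiro[1-benzofuran-2,9'-furo[2,3-h]chromene]-3,4'-dione (CNP0283000.1)
Conditions: H2 (1 atm), Pd/C (10 wt % palladium on carbon), THF–EtOAc, rt
Reagents that add atoms: none
Why: Hydrogenolysis over palladium cleaves the six aryl benzyl ethers and the benzyl–oxygen bond of the ketal, and the freed hemiketal should equilibrate by ring–chain tautomerism to the R epimer with its hydroxyl cis to, and hydrogen-bonded with, the benzofuranone carbonyl, while the quaternary spiro centre cannot epimerise.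

Compound list

1 | kaempferol, 3,5,7-trihydroxy-2-(4-hydroxyphenyl)-4H-chromen-4-one | O=c1c(O)c(-c2ccc(O)cc2)oc2cc(O)cc(O)c12 | starting material
2 | 3,5-dihydroxy-2-(4-hydroxyphenyl)-7-(methoxymethoxy)-4H-chromen-4-one | O=c1c(O)c(-c2ccc(O)cc2)oc2cc(OCOC)cc(O)c12 | intermediate
3 | 3,5-bis(benzyloxy)-2-[4-(benzyloxy)phenyl]-7-(methoxymethoxy)-4H-chromen-4-one | O=c1c(OCc2ccccc2)c(-c2ccc(OCc3ccccc3)cc2)oc2cc(OCOC)cc(OCc3ccccc3)c12 | intermediate
4 | 3,5-bis(benzyloxy)-2-[4-(benzyloxy)phenyl]-7-hydroxy-4H-chromen-4-one | O=c1c(OCc2ccccc2)c(-c2ccc(OCc3ccccc3)cc2)oc2cc(O)cc(OCc3ccccc3)c12 | intermediate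
5 | 5-fluorobenzene-1,3-diol | Oc1cc(O)cc(F)c1 | starting material
6 | 1,3-bis(benzyloxy)-5-fluorobenzene | Fc1cc(OCc2ccccc2)cc(OCc2ccccc2)c1 | intermediate
7 | N-[2,4-bis(benzyloxy)-6-fluorobenzylidene]-N-methylmethanaminium dichlorophosphate (not isolated) | C[N+](C)=Cc1c(F)cc(OCc2ccccc2)cc1OCc1ccccc1.[O-]P(=O)(Cl)Cl | intermediate
8 | 2,4-bis(benzyloxy)-6-fluorobenzaldehyde | O=Cc1c(F)cc(OCc2ccccc2)cc1OCc1ccccc1 | intermediate
9 | 1-[4-(benzyloxy)phenyl]ethanone | CC(=O)c1ccc(OCc2ccccc2)cc1 | starting material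
10 | lithium 1-[4-(benzyloxy)phenyl]ethenolate (not isolated) | [Li+].[O-]C(=C)c1ccc(OCc2ccccc2)cc1 | intermediate
11 | racemic 3-[2,4-bis(benzyloxy)-6-fluorophenyl]-1-[4-(benzyloxy)phenyl]-3-hydroxypropan-1-one | O=C(CC(O)c1c(F)cc(OCc2ccccc2)cc1OCc1ccccc1)c1ccc(OCc2ccccc2)cc1 | intermediate
12 | 1-[2,4-bis(benzyloxy)-6-fluorophenyl]-3-[4-(benzyloxy)phenyl]propane-1,3-dione (not isolated) | O=C(CC(=O)c1c(F)cc(OCc2ccccc2)cc1OCc1ccccc1)c1ccc(OCc2ccccc2)cc1 | intermediate
13 | 1-[2,4-bis(benzyloxy)-6-fluorophenyl]-3-[4-(benzyloxy)phenyl]propane-1,2,3-trione | O=C(C(=O)C(=O)c1c(F)cc(OCc2ccccc2)cc1OCc1ccccc1)c1ccc(OCc2ccccc2)cc1 | intermediate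
14 | (2R)-2-{3,5-bis(benzyloxy)-2-[4-(benzyloxy)phenyl]-7-hydroxy-4-oxo-4H-chromen-8-yl}-1-[2,4-bis(benzyloxy)-6-fluorophenyl]-3-[4-(benzyloxy)phenyl]-2-hydroxypropane-1,3-dione (not isolated) | O[C@@](C(=O)c1c(F)cc(OCc2ccccc2)cc1OCc1ccccc1)(C(=O)c1ccc(OCc2ccccc2)cc1)c1c(O)cc(OCc2ccccc2)c2c(=O)c(OCc3ccccc3)c(-c3ccc(OCc4ccccc4)cc3)oc12 | intermediate
15 | (8R,9S)-3,5-bis(benzyloxy)-9-[2,4-bis(benzyloxy)-6-fluorobenzoyl]-2,8-bis[4-(benzyloxy)phenyl]-8,9-dihydroxy-8,9-dihydro-4H-furo[2,3-h]chromen-4-one (not isolated) | O[C@]1(C(=O)c2c(F)cc(OCc3ccccc3)cc2OCc2ccccc2)c2c(cc(OCc3ccccc3)c3c(=O)c(OCc4ccccc4)c(-c4ccc(OCc5ccccc5)cc4)oc23)O[C@]1(O)c1ccc(OCc2ccccc2)cc1 | intermediate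
16 | (8R,9S)-3,5,8-tris(benzyloxy)-9-[2,4-bis(benzyloxy)-6-fluorobenzoyl]-2,8-bis[4-(benzyloxy)phenyl]-9-hydroxy-8,9-dihydro-4H-furo[2,3-h]chromen-4-one | O[C@]1(C(=O)c2c(F)cc(OCc3ccccc3)cc2OCc2ccccc2)c2c(cc(OCc3ccccc3)c3c(=O)c(OCc4ccccc4)c(-c4ccc(OCc5ccccc5)cc4)oc23)O[C@]1(OCc1ccccc1)c1ccc(OCc2ccccc2)cc1 | intermediate
17 | (2S,8'R)-3',4,5',6,8'-pentakis(benzyloxy)-2',8'-bis[4-(benzyloxy)phenyl]-8'H-spiro[1-benzofuran-2,9'-furo[2,3-h]chromene]-3,4'-dione | O=C1c2c(OCc3ccccc3)cc(OCc3ccccc3)cc2O[C@@]12c1c(cc(OCc3ccccc3)c3c(=O)c(OCc4ccccc4)c(-c4ccc(OCc5ccccc5)cc4)oc13)O[C@]2(OCc1ccccc1)c1ccc(OCc2ccccc2)cc1 | intermediate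
18 | (2S,8'R)-3',4,5',6,8'-pentahydroxy-2',8'-bis(4-hydroxyphenyl)-8'H-spiro[1-benzofuran-2,9'-furo[2,3-h]chromene]-3,4'-dione | O=C1c2c(O)cc(O)cc2O[C@@]12c1c(cc(O)c3c(=O)c(O)c(-c4ccc(O)cc4)oc13)O[C@]2(O)c1ccc(O)cc1 | target

Total step count: 10. Longest linear sequence: 7 steps (steps 4 to 10, from 5-fluorobenzene-1,3-diol).

Steps most likely to fail

Step 8 (Proposed new method). What may go wrong: insufficient facial discrimination between the two aroyl flanks of the triketone, slow C-alkylation of the acyl-deactivated phenoxide, or an acid-induced 1,2-acyl shift during ketalisation. The fallback uses known chemistry and sets out from 4 and 13. Heating both in acetic acid at 60 °C effects the uncatalysed Friedel–Crafts addition and hemiketalisation known for phenols with ninhydrin and diaryl triketones. This gives 14 and 15 as racemates, that is together with the enantiomeric open-chain carbinol F1 and the enantiomeric hemiketal F2. Ketalisation with BnOH and camphorsulfonic acid as in step 8 gives 16 together with the enantiomeric benzyl ketal F3. Preparative HPLC on a chiral stationary phase (amylose tris(3,5-dimethylphenylcarbamate)) separates the two, and the fallback comes back to the route at 16.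

Step 9. What may go wrong: slow five-membered ring closure, because the alkoxide must reach the arene carbon through a short tether while the single ketone activator is twisted out of conjugation, so that base-induced α-ketol rearrangement of the alkoxide competes. The fallback replaces SNAr by palladium-catalysed intramolecular etherification of a bromo analogue; it sets out from 4 and comes back at 17.
- Commercial 5-bromoresorcinol is benzylated as in step 4 to 1,3-bis(benzyloxy)-5-bromobenzene F4.
- Vilsmeier–Haack formylation as in step 5, through the bromo iminium salt F5, gives 2,4-bis(benzyloxy)-6-bromobenzaldehyde F6.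
- Aldol addition of enolate 10 gives the racemic bromo aldol F7.
- Dess–Martin oxidation as in step 7, through the bromo 1,3-diketone F8, gives the bromo triketone F9.
- Union with 4 under the conditions of step 8 gives, through the bromo open-chain carbinol F10 and the bromo hemiketal F11, the bromo benzyl ketal F12.
- Pd(OAc)2 (5 mol %), 2-(di-tert-butylphosphino)-2',4',6'-triisopropylbiphenyl (10 mol %), Cs2CO3, toluene, 80 °C then closes the same O1–C7a bond to give 17. Zerovalent palladium inserts into the C–Br bond ortho to the ketone, the tertiary alkoxide binds, and C–O reductive elimination follows from a six-membered palladacycle; this etherification of tertiary alcohols with aryl bromides is well established.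

Step 7. What may go wrong: stalling of the second oxidation at the diketone stage, or oxidative C–C cleavage of the triketone by excess periodinane. The fallback sets out from 11: Dess–Martin periodinane (1.2 equiv, CH2Cl2, rt) stops at the 1,3-diketone 12, which is isolated. Riley oxidation with SeO2 (1.2 equiv, dioxane, 90 °C) then oxidises the activated methylene to give 13, where the route is rejoined.

Further compounds

F1 | step 8 | (2S)-enantiomer of open-chain carbinol 14 | O[C@](C(=O)c1c(F)cc(OCc2ccccc2)cc1OCc1ccccc1)(C(=O)c1ccc(OCc2ccccc2)cc1)c1c(O)cc(OCc2ccccc2)c2c(=O)c(OCc3ccccc3)c(-c3ccc(OCc4ccccc4)cc3)oc12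
F2 | step 8 | (8S,9R)-enantiomer of hemiketal 15 | O[C@@]1(C(=O)c2c(F)cc(OCc3ccccc3)cc2OCc2ccccc2)c2c(cc(OCc3ccccc3)c3c(=O)c(OCc4ccccc4)c(-c4ccc(OCc5ccccc5)cc4)oc23)O[C@@]1(O)c1ccc(OCc2ccccc2)cc1
F3 | step 8 | (8S,9R)-enantiomer of benzyl ketal 16 | O[C@@]1(C(=O)c2c(F)cc(OCc3ccccc3)cc2OCc2ccccc2)c2c(cc(OCc3ccccc3)c3c(=O)c(OCc4ccccc4)c(-c4ccc(OCc5ccccc5)cc4)oc23)O[C@@]1(OCc1ccccc1)c1ccc(OCc2ccccc2)cc1
F4 | step 9 | 1,3-bis(benzyloxy)-5-bromobenzene | Brc1cc(OCc2ccccc2)cc(OCc2ccccc2)c1
F5 | step 9 | N-[2,4-bis(benzyloxy)-6-bromobenzylidene]-N-methylmethanaminium dichlorophosphate | C[N+](C)=Cc1c(Br)cc(OCc2ccccc2)cc1OCc1ccccc1.[O-]P(=O)(Cl)Cl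
F6 | step 9 | 2,4-bis(benzyloxy)-6-bromobenzaldehyde | O=Cc1c(Br)cc(OCc2ccccc2)cc1OCc1ccccc1
F7 | step 9 | racemic 3-[2,4-bis(benzyloxy)-6-bromophenyl]-1-[4-(benzyloxy)phenyl]-3-hydroxypropan-1-one | O=C(CC(O)c1c(Br)cc(OCc2ccccc2)cc1OCc1ccccc1)c1ccc(OCc2ccccc2)cc1
F8 | step 9 | 1-[2,4-bis(benzyloxy)-6-bromophenyl]-3-[4-(benzyloxy)phenyl]propane-1,3-dione | O=C(CC(=O)c1c(Br)cc(OCc2ccccc2)cc1OCc1ccccc1)c1ccc(OCc2ccccc2)cc1
F9 | step 9 | 1-[2,4-bis(benzyloxy)-6-bromophenyl]-3-[4-(benzyloxy)phenyl]propane-1,2,3-trione | O=C(C(=O)C(=O)c1c(Br)cc(OCc2ccccc2)cc1OCc1ccccc1)c1ccc(OCc2ccccc2)cc1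
F10 | step 9 | (2R)-2-{3,5-bis(benzyloxy)-2-[4-(benzyloxy)phenyl]-7-hydroxy-4-oxo-4H-chromen-8-yl}-1-[2,4-bis(benzyloxy)-6-bromophenyl]-3-[4-(benzyloxy)phenyl]-2-hydroxypropane-1,3-dione | O[C@@](C(=O)c1c(Br)cc(OCc2ccccc2)cc1OCc1ccccc1)(C(=O)c1ccc(OCc2ccccc2)cc1)c1c(O)cc(OCc2ccccc2)c2c(=O)c(OCc3ccccc3)c(-c3ccc(OCc4ccccc4)cc3)oc12
F11 | step 9 | (8R,9S)-3,5-bis(benzyloxy)-9-[2,4-bis(benzyloxy)-6-bromobenzoyl]-2,8-bis[4-(benzyloxy)phenyl]-8,9-dihydroxy-8,9-dihydro-4H-furo[2,3-h]chromen-4-one | O[C@]1(C(=O)c2c(Br)cc(OCc3ccccc3)cc2OCc2ccccc2)c2c(cc(OCc3ccccc3)c3c(=O)c(OCc4ccccc4)c(-c4ccc(OCc5ccccc5)cc4)oc23)O[C@]1(O)c1ccc(OCc2ccccc2)cc1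
F12 | step 9 | (8R,9S)-3,5,8-tris(benzyloxy)-9-[2,4-bis(benzyloxy)-6-bromobenzoyl]-2,8-bis[4-(benzyloxy)phenyl]-9-hydroxy-8,9-dihydro-4H-furo[2,3-h]chromen-4-one | O[C@]1(C(=O)c2c(Br)cc(OCc3ccccc3)cc2OCc2ccccc2)c2c(cc(OCc3ccccc3)c3c(=O)c(OCc4ccccc4)c(-c4ccc(OCc5ccccc5)cc4)oc23)O[C@]1(OCc1ccccc1)c1ccc(OCc2ccccc2)cc1
F0 | step 7 | none | none
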